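**Retrosynthetic overview**

1. Target 15 ← tert-butyl ester 14 (acidolysis) ← 4-O-tigloylation of 12 ← Mitsunobu inversion of the allylic C3 hydroxyl of cis-diol 10 with 6-methylheptanoic acid ← anti-osmylation of dienoate 9.
2. Dienoate 9 is cut through C1–C6 and C3=C4 (the later C3–C4 single bond) into crotonate γ-ylide 3 (C1–C2–C3 plus the carboxyl) and (S)-glycidaldehyde diacetate 6 (C4–C5–C6). Epoxide 6 comes from acrolein diacetate by epoxidation and hydrolytic kinetic resolution.
3. Enabling feature: in the cyclohexene ring, C1(CO2H)=C2–C3 is a vinylogous ester, so one ylide supplies a nucleophilic C1 and an olefinating C3. C4–C5(OAc)–C6 is a glyceraldehyde triad in which the C5 acetate oxygen can begin as an epoxide oxygen and C4 as an acylal; opening at C6 then frees O5 to take an acetyl from C4 and unmask the aldehyde.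
4. Ring order: the cyclohexene is the only ring and is closed in step 5. C5 comes from the resolution, C4 from osmylation anti to the acetate, C3 by inversion.

Key step: step 5

Remark: the SMILES is read as the all-trans (3R,4R,5S) triester (O3 and O5 cis, O4 trans to both) with a 6-methylheptanoyl group on O3; compounds 1, 4, 11 and 13 are taken as commercial.

**Route**

Step 1
Reactants: 1 tert-butyl (2E)-4-bromobut-2-enoate
Product: 2 [(2E)-4-tert-butoxy-4-oxobut-2-en-1-yl]triphenylphosphonium bromide
Conditions: PPh3 (1.0 equiv), toluene, rt; salt filtered off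
Reagents that add atoms: triphenylphosphine, c1ccc(cc1)P(c1ccccc1)c1ccccc1
Why: SN2 quaternisation of the primary allylic bromide by the phosphine should give the crystalline phosphonium salt.

Step 2
Reactants: 2 [(2E)-4-tert-butoxy-4-oxobut-2-en-1-yl]triphenylphosphonium bromide
Product: 3 tert-butyl (2E)-4-(triphenyl-λ5-phosphanylidene)but-2-enoate
Conditions: 1 M NaOH (aq), CH2Cl2, 0 °C; organic layer dried, ylide recrystallised free of halide
Reagents that add atoms: none
Why: deprotonation of the vinylogously ester-stabilised phosphonium salt should give the isolable allylidene ylide; bromide is removed because step 5 must be halide-free.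

Step 3
Reactants: 4 prop-2-ene-1,1-diyl diacetate (acrolein diacetate)
Product: 5 rac-(oxiran-2-yl)methanediyl diacetate
Conditions: mCPBA (1.5 equiv), 4,4'-thiobis(6-tert-butyl-3-methylphenol) (cat.), ClCH2CH2Cl, 60 °C
Reagents that add atoms: mCPBA (3-chloroperoxybenzoic acid), OOC(=O)c1cccc(Cl)c1
Why: Prilezhaev epoxidation; the alkene is deactivated by the allylic acylal, hence the hot, radical-inhibited conditions used for allyl esters, and the acylal should survive the weak acid by-product.

Step 4
Reactants: 5 rac-(oxiran-2-yl)methanediyl diacetate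
Product: 6 [(2S)-oxiran-2-yl]methanediyl diacetate
Conditions: (R,R)-N,N'-bis(3,5-di-tert-butylsalicylidene)-1,2-cyclohexanediaminocobalt acetate [(R,R)-(salen)Co(OAc), trivalent cobalt] (0.5 mol%), H2O (0.55 equiv), THF, 0 °C to rt; 6 distilled from the diol
Reagents that add atoms: none
Why: hydrolytic kinetic resolution (Jacobsen) of a terminal epoxide should leave one enantiomer untouched, which fixes the C5 stereocentre under catalyst control. The (R,R)-complex is chosen on the usual spatial model (CH(OAc)2 outranks the ring CH2, so the descriptor is reversed relative to alkyl oxiranes); the sense would be confirmed on a small scale and the antipodal complex used if needed.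

Step 5
Reactants: 3 tert-butyl (2E)-4-(triphenyl-λ5-phosphanylidene)but-2-enoate; 6 [(2S)-oxiran-2-yl]methanediyl diacetate
Product: 9 tert-butyl (5S)-5-(acetyloxy)cyclohexa-1,3-diene-1-carboxylate, via oxidophosphonium betaine 7 (not isolated), via acetoxy aldehyde ylide 8 (not isolated)
Conditions: 3 (1.05 equiv), LiClO4 (1 equiv), iPr2NEt (1.2 equiv), MeCN (0.05 M), 50 °C, halide-free
Reagents that add atoms: none
Why: Proposed new method: the ambident ylide 3 should attack the terminal epoxide carbon C6 of 6 through its enolate-like γ-carbon (the future C1; the α-carbon is shielded by PPh3), with LiClO4 activating the oxirane as in metal-salt-promoted aminolysis of epoxides, to give betaine 7; proton transfer from the doubly activated C1–H restores the ylide, and the C5 oxygen takes an acetyl group from the neighbouring acylal by a five-membered 1,2-O-to-O acyl shift, which installs the C5 acetate and releases the C4 aldehyde of 8 only after the C1–C6 bond exists. Intramolecular Wittig olefination (6-exo-trig attack of ylide carbon C3 on C4=O, then loss of Ph3PO) closes the only ring and forms C3=C4, the masked form of the C3–C4 bond. The closest known reactions are the [3+3] Michael–Wittig annulation of this type of allylidenephosphorane with enals and its γ-alkylation–Wittig annulation with α-halo ketones; new are the epoxide as alkylating agent and the unmasking by acyl shift. No new stereocentre is created: C5 is carried over from 6 because the epoxide opens at C6, and the aldehyde is trapped by the ylide already in place before its α-centre can enolise. The step needs γ- over α-alkylation, attack at the CH2 and not at the acylal carbonyls, and absence of halide (which would open 6 and lead by elimination to achiral 2-acetoxyacrolein); the tert-butyl ester blocks γ-lactonisation by the C5 alkoxide, and iPr2NEt takes up the acetic acid that would otherwise protonate the ylide.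

Step 6
Reactants: 9 tert-butyl (5S)-5-(acetyloxy)cyclohexa-1,3-diene-1-carboxylate
Product: 10 tert-butyl (3S,4S,5S)-5-(acetyloxy)-3,4-dihydroxycyclohex-1-ene-1-carboxylate
Conditions: OsO4 (2 mol%), NMO (1.2 equiv), citric acid (0.5 equiv), acetone/H2O 4:1, 0 °C to rt
Reagents that add atoms: N-methylmorpholine N-oxide, C[N+]1([O-])CCOCC1, and water, O (oxygen delivered through OsO4, O=[Os](=O)(=O)=O)
Why: Upjohn dihydroxylation should take the electron-richer distal alkene C3=C4 and leave the ester-conjugated C1=C2; suprafacial addition anti to the allylic acetate (the usual empirical rule for osmylation of allylic esters) sets C3 and C4 both trans to the C5 acetate, and the citric acid buffer suppresses O5-to-O4 acetyl migration.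

Step 7
Reactants: 10 tert-butyl (3S,4S,5S)-5-(acetyloxy)-3,4-dihydroxycyclohex-1-ene-1-carboxylate; 11 6-methylheptanoic acid
Product: 12 tert-butyl (3R,4R,5S)-5-(acetyloxy)-4-hydroxy-3-[(6-methylheptanoyl)oxy]cyclohex-1-ene-1-carboxylate
Conditions: PPh3 (1.3 equiv), DIAD (1.3 equiv), 11 (1.3 equiv), THF, −20 to 0 °C
Reagents that add atoms: none
Why: Mitsunobu esterification should occur at the allylic, less hindered C3 hydroxyl, as known for shikimate esters, and not at the C4 hydroxyl flanked by two oxygenated carbons; SN2 inversion at C3 sets the 3,4-trans relationship, SN2' is excluded because C1 is fully substituted, and a cis-diol cannot close to an epoxide.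

Step 8
Reactants: 12 tert-butyl (3R,4R,5S)-5-(acetyloxy)-4-hydroxy-3-[(6-methylheptanoyl)oxy]cyclohex-1-ene-1-carboxylate; 13 (2E)-2-methylbut-2-enoyl chloride (tigloyl chloride)
Product: 14 tert-butyl (3R,4R,5S)-5-(acetyloxy)-4-{[(2E)-2-methylbut-2-enoyl]oxy}-3-[(6-methylheptanoyl)oxy]cyclohex-1-ene-1-carboxylate
Conditions: 13 (2 equiv), pyridine (4 equiv), DMAP (0.2 equiv), CH2Cl2, 0 °C to rt
Reagents that add atoms: none
Why: DMAP-catalysed acylation of the remaining secondary hydroxyl; pyridine instead of a trialkylamine avoids vinylketene formation and deconjugation of the tigloyl group, and the low temperature limits trans-vicinal acyl migration; no stereocentre is touched.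

Step 9
Reactants: 14 tert-butyl (3R,4R,5S)-5-(acetyloxy)-4-{[(2E)-2-methylbut-2-enoyl]oxy}-3-[(6-methylheptanoyl)oxy]cyclohex-1-ene-1-carboxylate
Product: 15 (3R,4R,5S)-5-(acetyloxy)-4-{[(2E)-2-methylbut-2-enoyl]oxy}-3-[(6-methylheptanoyl)oxy]cyclohex-1-ene-1-carboxylic acid (target)
Conditions: CF3CO2H/CH2Cl2 1:4, 0 °C to rt
Reagents that add atoms: none
Why: acidolysis of the tert-butyl ester by alkyl–oxygen cleavage should leave the three secondary esters, the tiglate geometry and the enoate untouched.

**Compound list**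

1 | tert-butyl (2E)-4-bromobut-2-enoate | CC(C)(C)OC(=O)/C=C/CBr | starting material
2 | [(2E)-4-tert-butoxy-4-oxobut-2-en-1-yl]triphenylphosphonium bromide | CC(C)(C)OC(=O)/C=C/C[P+](c1ccccc1)(c1ccccc1)c1ccccc1.[Br-] | intermediate
3 | tert-butyl (2E)-4-(triphenyl-λ5-phosphanylidene)but-2-enoate | CC(C)(C)OC(=O)/C=C/C=P(c1ccccc1)(c1ccccc1)c1ccccc1 | intermediate
4 | prop-2-ene-1,1-diyl diacetate | CC(=O)OC(OC(C)=O)C=C | starting material
5 | rac-(oxiran-2-yl)methanediyl diacetate | CC(=O)OC(OC(C)=O)C1CO1 | intermediate
6 | [(2S)-oxiran-2-yl]methanediyl diacetate | CC(=O)OC(OC(C)=O)[C@@H]1CO1 | intermediate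
7 | tert-butyl (3E)-2-[(2S)-3,3-bis(acetyloxy)-2-oxidopropyl]-4-(triphenylphosphaniumyl)but-3-enoate (betaine, both C2 epimers) | CC(=O)OC(OC(C)=O)[C@@H]([O-])CC(C(=O)OC(C)(C)C)/C=C/[P+](c1ccccc1)(c1ccccc1)c1ccccc1 | intermediate (not isolated)
8 | tert-butyl (2E)-2-[(2S)-2-(acetyloxy)-3-oxopropyl]-4-(triphenyl-λ5-phosphanylidene)but-2-enoate | O=C[C@@H](OC(C)=O)C/C(C(=O)OC(C)(C)C)=C\C=P(c1ccccc1)(c1ccccc1)c1ccccc1 | intermediate (not isolated)
9 | tert-butyl (5S)-5-(acetyloxy)cyclohexa-1,3-diene-1-carboxylate | CC(=O)O[C@@H]1C=CC=C(C1)C(=O)OC(C)(C)C | intermediate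
10 | tert-butyl (3S,4S,5S)-5-(acetyloxy)-3,4-dihydroxycyclohex-1-ene-1-carboxylate | O[C@@H]1[C@@H](OC(C)=O)CC(C(=O)OC(C)(C)C)=C[C@@H]1O | intermediate
11 | 6-methylheptanoic acid | CC(C)CCCCC(=O)O | starting material
12 | tert-butyl (3R,4R,5S)-5-(acetyloxy)-4-hydroxy-3-[(6-methylheptanoyl)oxy]cyclohex-1-ene-1-carboxylate | O[C@@H]1[C@@H](OC(C)=O)CC(C(=O)OC(C)(C)C)=C[C@H]1OC(=O)CCCCC(C)C | intermediate
13 | (2E)-2-methylbut-2-enoyl chloride | C/C=C(\C)C(Cl)=O | starting material
14 | tert-butyl (3R,4R,5S)-5-(acetyloxy)-4-{[(2E)-2-methylbut-2-enoyl]oxy}-3-[(6-methylheptanoyl)oxy]cyclohex-1-ene-1-carboxylate | C/C=C(\C)C(=O)O[C@@H]1[C@@H](OC(C)=O)CC(C(=O)OC(C)(C)C)=C[C@H]1OC(=O)CCCCC(C)C | intermediate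
15 | (3R,4R,5S)-5-(acetyloxy)-4-{[(2E)-2-methylbut-2-enoyl]oxy}-3-[(6-methylheptanoyl)oxy]cyclohex-1-ene-1-carboxylic acid | C/C=C(\C)C(=O)O[C@@H]1[C@@H](OC(C)=O)CC(C(=O)O)=C[C@H]1OC(=O)CCCCC(C)C | target

**Step count and risks**

Total step count: 9. Longest linear sequence: 7 steps (1 → 2 → 3 → 9 → 10 → 12 → 14 → 15, or equally 4 → 5 → 6 → 9 → … → 15).

Steps most likely to fail:

Step 5 (proposed new method). The stabilised ylide may open the epoxide too slowly or through its α-carbon, and any elimination to the achiral enal before ring closure would erode the enantiomeric purity. The fallback uses known chemistry and sets out from ylide 3. Commercial 2,2-dimethyl-1,3-dioxan-5-one would be O-acetylated through its potassium enolate (KN(SiMe3)2, then Ac2O, THF, −78 °C) to 2,2-dimethyl-4H-1,3-dioxin-5-yl acetate F1. Retro-hetero-Diels–Alder thermolysis of F1 in toluene would give 3-oxoprop-1-en-2-yl acetate (2-acetoxyacrolein) F2. The known Michael–Wittig [3+3] annulation of 3 with the enal F2 (CH2Cl2, rt) would give racemic tert-butyl 5-(acetyloxy)cyclohexa-1,3-diene-1-carboxylate F3. This would be resolved by preparative chromatography on a chiral stationary phase; the (5R)-enantiomer, tert-butyl (5R)-5-(acetyloxy)cyclohexa-1,3-diene-1-carboxylate F4, is discarded and the (5S)-enantiomer is compound 9, where the route is rejoined.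

Step 7. Activation of the allylic alcohol may lead to elimination and aromatisation, or esterification may stray to the C4 hydroxyl. The fallback sets out from 9 and returns at 12 without passing through 10. Epoxidation of the distal alkene anti to the acetate (mCPBA, NaHCO3, CH2Cl2, 0 °C) would give tert-butyl (1S,5S,6R)-5-(acetyloxy)-7-oxabicyclo[4.1.0]hept-2-ene-3-carboxylate F5. SN2 opening at the allylic carbon with acid 11 and Cs2CO3 (cat.) in DMF at 40 °C would deliver the 3-O-acyl, 4-hydroxy pattern with the same inversion at C3, that is 12.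

Step 8. Acylation of the hindered C4 hydroxyl may be slow enough for acyl migration from O3 or O5 to scramble the ester pattern. The fallback sets out from 10 and returns at 14, acylating C4 before the C3 ester exists. Silylation of the allylic C3 hydroxyl (Et3SiCl, imidazole, CH2Cl2, −40 °C) would give tert-butyl (3S,4R,5S)-5-(acetyloxy)-4-hydroxy-3-[(triethylsilyl)oxy]cyclohex-1-ene-1-carboxylate F6. Tigloylation with 13 (pyridine, DMAP) would give tert-butyl (3S,4R,5S)-5-(acetyloxy)-4-{[(2E)-2-methylbut-2-enoyl]oxy}-3-[(triethylsilyl)oxy]cyclohex-1-ene-1-carboxylate F7. Desilylation with HF·pyridine would give tert-butyl (3S,4S,5S)-5-(acetyloxy)-3-hydroxy-4-{[(2E)-2-methylbut-2-enoyl]oxy}cyclohex-1-ene-1-carboxylate F8. Mitsunobu inversion of F8 with 11 (PPh3, DIAD, THF) would give 14.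

**Further compounds**

F1 | step 5 | 2,2-dimethyl-4H-1,3-dioxin-5-yl acetate | CC(=O)OC1=COC(C)(C)OC1
F2 | step 5 | 3-oxoprop-1-en-2-yl acetate | CC(=O)OC(=C)C=O
F3 | step 5 | rac-tert-butyl 5-(acetyloxy)cyclohexa-1,3-diene-1-carboxylate | CC(=O)OC1C=CC=C(C1)C(=O)OC(C)(C)C
F4 | step 5 | tert-butyl (5R)-5-(acetyloxy)cyclohexa-1,3-diene-1-carboxylate | CC(=O)O[C@H]1C=CC=C(C1)C(=O)OC(C)(C)C
F5 | step 7 | tert-butyl (1S,5S,6R)-5-(acetyloxy)-7-oxabicyclo[4.1.0]hept-2-ene-3-carboxylate | CC(=O)O[C@H]1CC(C(=O)OC(C)(C)C)=C[C@@H]2O[C@H]12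
F6 | step 8 | tert-butyl (3S,4R,5S)-5-(acetyloxy)-4-hydroxy-3-[(triethylsilyl)oxy]cyclohex-1-ene-1-carboxylate | O[C@@H]1[C@@H](OC(C)=O)CC(C(=O)OC(C)(C)C)=C[C@@H]1O[Si](CC)(CC)CC
F7 | step 8 | tert-butyl (3S,4R,5S)-5-(acetyloxy)-4-{[(2E)-2-methylbut-2-enoyl]oxy}-3-[(triethylsilyl)oxy]cyclohex-1-ene-1-carboxylate | C/C=C(\C)C(=O)O[C@@H]1[C@@H](OC(C)=O)CC(C(=O)OC(C)(C)C)=C[C@@H]1O[Si](CC)(CC)CC
F8 | step 8 | tert-butyl (3S,4S,5S)-5-(acetyloxy)-3-hydroxy-4-{[(2E)-2-methylbut-2-enoyl]oxy}cyclohex-1-ene-1-carboxylate | C/C=C(\C)C(=O)O[C@@H]1[C@@H](OC(C)=O)CC(C(=O)OC(C)(C)C)=C[C@@H]1O
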